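**Retrosynthetic overview**
- The target is unmasked last by global hydrogenolysis of a tri-O-benzyl flavonol; its 3-OH comes from epoxidation of the flavone C2=C3 bond and acid-mediated epoxide opening.
- Ring C (the pyranone) is formed by oxidative cyclization of a 2'-hydroxychalcone.
- The chalcone comes from the key C–C bond formation: a Claisen–Schmidt crossed aldol condensation between a 4,6-di-O-benzylated phloroacetophenone (ring A fragment) and (R)-3-benzyloxy-2,2-dimethylchroman-6-carbaldehyde (ring B fragment).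
- The aldehyde comes from a nitrile; the stereocenter is set by Jacobsen epoxidation of 6-cyano-2,2-dimethylchromene followed by benzylic C–O hydrogenolysis; the chromene comes from 4-hydroxybenzonitrile by propargyl ether Claisen rearrangement.
- Ring order: the dimethylpyran ring of the chroman is formed first, ring C of the flavone last; ring A and the benzo ring of the chroman are bought.

Stereochemical reading: the one stereocenter in the SMILES (C3 of the chroman) is (R), and the route is built for that enantiomer.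

**Route**

Step 1
Reactants: 1 4-hydroxybenzonitrile; 2 3-chloro-3-methylbut-1-yne
Product: 3 4-[(2-methylbut-3-yn-2-yl)oxy]benzonitrile
Conditions: K2CO3, KI (cat.), acetone, reflux
Reagents that add atoms: none
Why: Williamson-type O-alkylation of the acidic cyanophenoxide with the tertiary propargylic chloride is the standard entry to aryl 1,1-dimethylpropargyl ethers.

Step 2
Reactants: 3 4-[(2-methylbut-3-yn-2-yl)oxy]benzonitrile
Product: 5 2,2-dimethyl-2H-chromene-6-carbonitrile, via o-allenylphenol 4 (not isolated)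
Conditions: o-dichlorobenzene, 180 °C
Reagents that add atoms: none
Why: Thermal aromatic propargyl Claisen rearrangement gives the o-allenylphenol, which closes the 2,2-dimethyl-2H-pyran ring by 1,5-hydrogen shift and 6π oxa-electrocyclization.

Step 3
Reactants: 5 2,2-dimethyl-2H-chromene-6-carbonitrile
Product: 6 (3R,4R)-3,4-epoxy-2,2-dimethylchroman-6-carbonitrile
Conditions: (R,R)-Jacobsen catalyst C36H52ClMnN2O2 [chloride complex of trivalent manganese with (R,R)-N,N'-bis(3,5-di-tert-butylsalicylidene)cyclohexane-1,2-diamine] (2 mol %), 4-phenylpyridine N-oxide (10 mol %), aq NaOCl buffered with Na2HPO4 (pH 11.3), CH2Cl2, 0 °C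
Reagents that add atoms: sodium hypochlorite, [Na+].[O-]Cl
Why: Jacobsen–Katsuki asymmetric epoxidation of this cis, aryl-conjugated chromene is a benchmark high-ee case, and the (R,R)-ligand delivers the oxo oxygen to the face that gives the cis-fused (3R,4R)-epoxide, which can be recrystallized to raise the ee.

Step 4
Reactants: 6 (3R,4R)-3,4-epoxy-2,2-dimethylchroman-6-carbonitrile
Product: 7 (3R)-3-hydroxy-2,2-dimethylchroman-6-carbonitrile
Conditions: H2 (1 atm), 10 % Pd/C, EtOAc, rt, stopped after 1 equiv of H2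
Reagents that add atoms: none
Why: Catalytic hydrogenolysis cleaves only the benzylic C4–O bond of the aryl epoxide, so C4 becomes CH2 while the C3–O bond and its (R) configuration from step 3 are untouched.

Step 5
Reactants: 7 (3R)-3-hydroxy-2,2-dimethylchroman-6-carbonitrile
Product: 8 (3R)-3-(benzyloxy)-2,2-dimethylchroman-6-carbonitrile
Conditions: NaH, BnBr, n-Bu4NI (cat.), DMF, 0 °C → rt
Reagents that add atoms: benzyl bromide, BrCc1ccccc1
Why: Williamson etherification of the sodium alkoxide masks the secondary alcohol for the later oxidation steps without touching the C–O stereocenter or the non-enolizable aryl nitrile.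

Step 6
Reactants: 8 (3R)-3-(benzyloxy)-2,2-dimethylchroman-6-carbonitrile
Product: 10 (3R)-3-(benzyloxy)-2,2-dimethylchroman-6-carbaldehyde, via aluminium aldimine 9 (not isolated)
Conditions: i-Bu2AlH (1.3 equiv), CH2Cl2, −78 °C; then 1 M aq HCl, 0 °C
Reagents that add atoms: water, O
Why: Partial reduction of the nitrile by i-Bu2AlH stops at the N-aluminated aldimine, which is hydrolysed to the aldehyde on acidic work-up, while the ethers are inert.

Step 7
Reactants: 11 1-(2,4,6-trihydroxyphenyl)ethanone
Product: 12 1-[2,4-bis(benzyloxy)-6-hydroxyphenyl]ethanone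
Conditions: BnBr (2.05 equiv), K2CO3, DMF, rt
Reagents that add atoms: benzyl bromide, BrCc1ccccc1
Why: Williamson etherification stops at the dibenzyl ether because the last ortho hydroxyl is deactivated by its strong hydrogen bond to the ketone, which leaves the free 2'-OH needed for ring C.

Step 8
Reactants: 12 1-[2,4-bis(benzyloxy)-6-hydroxyphenyl]ethanone; 10 (3R)-3-(benzyloxy)-2,2-dimethylchroman-6-carbaldehyde
Product: 14 (E)-1-[2,4-bis(benzyloxy)-6-hydroxyphenyl]-3-[(3R)-3-(benzyloxy)-2,2-dimethylchroman-6-yl]prop-2-en-1-one, via aldol adduct 13 (not isolated)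
Conditions: KOH (50 % aq), EtOH/THF, rt, 36 h
Reagents that add atoms: none
Why: In this Claisen–Schmidt crossed aldol condensation the enolate of methyl ketone 12 adds to the non-enolizable aldehyde 10 to forge the bond joining the two fragments, and E1cB dehydration of the aldol gives the conjugated (E)-chalcone without affecting the remote stereocenter, which has no acidic hydrogen.

Step 9
Reactants: 14 (E)-1-[2,4-bis(benzyloxy)-6-hydroxyphenyl]-3-[(3R)-3-(benzyloxy)-2,2-dimethylchroman-6-yl]prop-2-en-1-one
Product: 16 5,7-bis(benzyloxy)-2-[(3R)-3-(benzyloxy)-2,2-dimethylchroman-6-yl]-4H-chromen-4-one, via flavanone 15 (not isolated)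
Conditions: I2 (10 mol %), DMSO, 130 °C
Reagents that add atoms: none
Why: Iodine-catalysed oxidative cyclization of the 2'-hydroxychalcone (oxa-Michael ring closure, α-iodination and loss of HI, with DMSO as the terminal oxidant) is the standard route to benzyl-protected flavones.

Step 10
Reactants: 16 5,7-bis(benzyloxy)-2-[(3R)-3-(benzyloxy)-2,2-dimethylchroman-6-yl]-4H-chromen-4-one
Product: 18 5,7-bis(benzyloxy)-2-[(3R)-3-(benzyloxy)-2,2-dimethylchroman-6-yl]-3-hydroxy-4H-chromen-4-one, via flavone epoxide 17 (not isolated)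
Conditions: dimethyldioxirane (acetone solution, 3 equiv), CH2Cl2, 0 °C → rt; then p-TsOH·H2O (cat.), CH2Cl2, rt
Reagents that add atoms: dimethyldioxirane, CC1(C)OO1
Why: Dimethyldioxirane epoxidizes the C2=C3 bond of the alkoxy-activated flavone under neutral conditions, and acid-catalysed opening of the epoxide at C2 followed by loss of the C3 proton gives the 3-hydroxyflavone.

Step 11
Reactants: 18 5,7-bis(benzyloxy)-2-[(3R)-3-(benzyloxy)-2,2-dimethylchroman-6-yl]-3-hydroxy-4H-chromen-4-one
Product: 19 3,5,7-trihydroxy-2-[(3R)-3-hydroxy-2,2-dimethylchroman-6-yl]-4H-chromen-4-one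
Conditions: H2 (1 atm), 20 % Pd(OH)2/C, THF/MeOH, rt
Reagents that add atoms: none
Why: Catalytic hydrogenolysis removes the two aryl benzyl ethers and the alkyl benzyl ether in one operation, while the flavonol core, the non-benzylic chroman C–O bonds and the (R) carbinol center are stable to these conditions.

**Compound list**
1 | 4-hydroxybenzonitrile | N#Cc1ccc(O)cc1 | starting material
2 | 3-chloro-3-methylbut-1-yne | CC(C)(Cl)C#C | starting material
3 | 4-[(2-methylbut-3-yn-2-yl)oxy]benzonitrile | CC(C)(C#C)Oc1ccc(C#N)cc1 | intermediate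
4 | 4-hydroxy-3-(3-methylbuta-1,2-dien-1-yl)benzonitrile (o-allenylphenol) | CC(C)=C=Cc1cc(C#N)ccc1O | intermediate (not isolated)
5 | 2,2-dimethyl-2H-chromene-6-carbonitrile | CC1(C)C=Cc2cc(C#N)ccc2O1 | intermediate
6 | (3R,4R)-3,4-epoxy-2,2-dimethylchroman-6-carbonitrile (cis-fused epoxide, chroman numbering) | CC1(C)Oc2ccc(C#N)cc2[C@H]3O[C@@H]13 | intermediate
7 | (3R)-3-hydroxy-2,2-dimethylchroman-6-carbonitrile | CC1(C)Oc2ccc(C#N)cc2C[C@H]1O | intermediate
8 | (3R)-3-(benzyloxy)-2,2-dimethylchroman-6-carbonitrile | CC1(C)Oc2ccc(C#N)cc2C[C@H]1OCc1ccccc1 | intermediate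
9 | N-(diisobutylalumino) aldimine of aldehyde 10 (aluminium aldimine) | CC1(C)Oc2ccc(C=N[Al](CC(C)C)CC(C)C)cc2C[C@H]1OCc1ccccc1 | intermediate (not isolated)
10 | (3R)-3-(benzyloxy)-2,2-dimethylchroman-6-carbaldehyde | CC1(C)Oc2ccc(C=O)cc2C[C@H]1OCc1ccccc1 | intermediate
11 | 1-(2,4,6-trihydroxyphenyl)ethanone | CC(=O)c1c(O)cc(O)cc1O | starting material
12 | 1-[2,4-bis(benzyloxy)-6-hydroxyphenyl]ethanone | CC(=O)c1c(O)cc(OCc2ccccc2)cc1OCc1ccccc1 | intermediate
13 | 1-[2,4-bis(benzyloxy)-6-hydroxyphenyl]-3-[(3R)-3-(benzyloxy)-2,2-dimethylchroman-6-yl]-3-hydroxypropan-1-one (aldol adduct, both epimers at the new carbinol carbon) | CC1(C)Oc2ccc(C(O)CC(=O)c3c(O)cc(OCc4ccccc4)cc3OCc3ccccc3)cc2C[C@H]1OCc1ccccc1 | intermediate (not isolated)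
14 | (E)-1-[2,4-bis(benzyloxy)-6-hydroxyphenyl]-3-[(3R)-3-(benzyloxy)-2,2-dimethylchroman-6-yl]prop-2-en-1-one | CC1(C)Oc2ccc(/C=C/C(=O)c3c(O)cc(OCc4ccccc4)cc3OCc3ccccc3)cc2C[C@H]1OCc1ccccc1 | intermediate
15 | 5,7-bis(benzyloxy)-2-[(3R)-3-(benzyloxy)-2,2-dimethylchroman-6-yl]chroman-4-one (flavanone, both C2 epimers) | CC1(C)Oc2ccc(C3CC(=O)c4c(OCc5ccccc5)cc(OCc5ccccc5)cc4O3)cc2C[C@H]1OCc1ccccc1 | intermediate (not isolated)
16 | 5,7-bis(benzyloxy)-2-[(3R)-3-(benzyloxy)-2,2-dimethylchroman-6-yl]-4H-chromen-4-one | CC1(C)Oc2ccc(-c3cc(=O)c4c(OCc5ccccc5)cc(OCc5ccccc5)cc4o3)cc2C[C@H]1OCc1ccccc1 | intermediate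
17 | 5,7-bis(benzyloxy)-2-[(3R)-3-(benzyloxy)-2,2-dimethylchroman-6-yl]-2,3-epoxychroman-4-one (flavone epoxide, both epoxide diastereomers) | CC1(C)Oc2ccc(C35OC3C(=O)c3c(OCc6ccccc6)cc(OCc6ccccc6)cc3O5)cc2C[C@H]1OCc1ccccc1 | intermediate (not isolated)
18 | 5,7-bis(benzyloxy)-2-[(3R)-3-(benzyloxy)-2,2-dimethylchroman-6-yl]-3-hydroxy-4H-chromen-4-one | CC1(C)Oc2ccc(-c3oc4cc(OCc5ccccc5)cc(OCc5ccccc5)c4c(=O)c3O)cc2C[C@H]1OCc1ccccc1 | intermediate
19 | 3,5,7-trihydroxy-2-[(3R)-3-hydroxy-2,2-dimethylchroman-6-yl]-4H-chromen-4-one (CNP0411714.1) | CC1(C)Oc2ccc(-c3oc4cc(O)cc(O)c4c(=O)c3O)cc2C[C@H]1O | target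

**Totals**
Total step count: 11. Longest linear sequence: 10 steps (steps 1–6, then 8–11, from 4-hydroxybenzonitrile); step 7 is the one-step side branch.

**Three steps most likely to fail, with fallbacks**

Step 4. The benzylic hydrogenolysis must stop before the aryl nitrile is reduced. The fallback sets out from epoxide 6 and replaces hydrogenation by ionic opening and radical reduction. LiBr/AcOH in THF at 0 °C delivers bromide to the benzylic C4 with inversion and gives the trans-bromohydrin (3S,4S)-4-bromo-3-hydroxy-2,2-dimethylchroman-6-carbonitrile F1. The spatial arrangement at C3 is unchanged; only the descriptor changes, because bromine raises the priority of C4. Radical debromination with n-Bu3SnH and AIBN in toluene at 80 °C, to which the nitrile is inert, comes back to the route at chromanol 7.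

Step 10. Dimethyldioxirane must epoxidize an electron-poor enone faster than it oxidizes the benzylic C–H bonds of the alkyl benzyl ether. The fallback sets out from chalcone 14 and bypasses the flavone by Algar–Flynn–Oyamada oxidation (30 % aq H2O2, NaOH, MeOH/THF, 0 °C). Cyclization with α-hydroxylation gives the dihydroflavonol 5,7-bis(benzyloxy)-2-[(3R)-3-(benzyloxy)-2,2-dimethylchroman-6-yl]-3-hydroxychroman-4-one F2, which is oxidized further in the same flask. The sequence comes back to the route at flavonol 18; the low temperature is meant to suppress the competing aurone pathway.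

Step 11. The hindered secondary alkyl benzyl ether may lag behind the two aryl benzyl ethers, and forcing the hydrogenation risks reducing the pyranone ring. The fallback sets out from 18 and cleaves all three benzyl ethers by Lewis acid instead of hydrogen: BCl3 with pentamethylbenzene as benzyl-cation scavenger, CH2Cl2, −78 °C, then MeOH quench. It comes back to the route at target 19 and makes no new compound (F0).

**Further compounds**
F1 | step 4 | (3S,4S)-4-bromo-3-hydroxy-2,2-dimethylchroman-6-carbonitrile (trans-bromohydrin) | CC1(C)Oc2ccc(C#N)cc2[C@H](Br)[C@H]1O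
F2 | step 10 | 5,7-bis(benzyloxy)-2-[(3R)-3-(benzyloxy)-2,2-dimethylchroman-6-yl]-3-hydroxychroman-4-one (2,3-trans dihydroflavonol, both trans diastereomers) | CC1(C)Oc2ccc(C3Oc4cc(OCc5ccccc5)cc(OCc5ccccc5)c4C(=O)C3O)cc2C[C@H]1OCc1ccccc1
F0 | step 11 | none | none
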